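**Retrosynthetic overview**

1. Ring B (the dearomatised trione ring) is opened at two acyl–carbon bonds: from the ring carbonyl carbon on one side of the benzylated ring carbon to the butanoyl-bearing carbon, and from the carbonyl (enol) carbon on its other side to the methyl/prenyl quaternary carbon. This leaves a ring-A-benzylmalonyl 1,3-dielectrophile and an acyclic C13 1,3-dinucleophile.
2. Enabling feature: ring B is a cyclohexane-1,3,5-trione. Its benzylated carbon with the two flanking carbonyl carbons is a malonyl unit, and the butanoyl-bearing carbon and the quaternary carbon are the two α-carbons of the third ring carbonyl. The ring-A hydroxyl ortho to the CH2 bridge can hold one malonyl carbonyl as a six-membered aryl lactone and is given back as the free phenol.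
3. Dielectrophile from phloroglucinol: C-hexanoylation, 4-O-methylation, one-pot benzylation/lactonisation with formaldehyde and Meldrum's acid, acid chloride, ketene. Dinucleophile: prenylated propionamide, ynone, vinylogous amide of (S)-2-(methoxymethyl)pyrrolidine, 1-amino-3-siloxydiene.
4. Key union: a (3+3) double C-acylation through two ketenes builds ring B and its quaternary carbon in one operation and frees the phenol. The amine auxiliary makes the two epimers separable diastereomers and is hydrolysed off in the last step.
5. Ring order: ring A is bought; the temporary lactone ring is closed in step 3; ring B is closed last, in step 8, as the lactone opens.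

Key step: step 8

Assumption: the trione ring is treated as one compound in all its enol tautomers (drawn as in the target formula). No facial selectivity is counted on at the new quaternary carbon; the wanted epimer is isolated as one diastereomer of the auxiliary-bearing product 22.

**Route**

Step 1
Reactants: 1 phloroglucinol; 2 hexanoyl chloride
Product: 3 1-(2,4,6-trihydroxyphenyl)hexan-1-one
Conditions: AlCl3, PhNO2/CH2Cl2, 0 °C → 40 °C; aq. HCl
Reagents that add atoms: none
Why: Friedel–Crafts acylation of the electron-rich triol stops after one acyl group because the chelated aryl ketone deactivates the ring.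

Step 2
Reactants: 3 1-(2,4,6-trihydroxyphenyl)hexan-1-one
Product: 4 1-(2,6-dihydroxy-4-methoxyphenyl)hexan-1-one
Conditions: Me2SO4 (1 equiv), K2CO3, acetone, rt
Reagents that add atoms: dimethyl sulfate COS(=O)(=O)OC
Why: Williamson-type O-methylation is selective for the para hydroxyl because the two ortho hydroxyls are hydrogen-bonded to the ketone and less acidic, and one equivalent of dimethyl sulfate limits over-methylation.

Step 3
Reactants: 4 1-(2,6-dihydroxy-4-methoxyphenyl)hexan-1-one; 5 2,2-dimethyl-1,3-dioxane-4,6-dione (Meldrum's acid); 6 formaldehyde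
Product: 9 8-hexanoyl-7-hydroxy-5-methoxy-2-oxochromane-3-carboxylic acid, via methylidene Meldrum's acid 7 (not isolated), via arylmethyl Meldrum's acid 8 (not isolated)
Conditions: cat. L-proline, MeCN, rt (slow addition of aq. CH2O), then 50 °C
Reagents that add atoms: none
Why: Knoevenagel condensation gives the methylidene dione 7, which one of the two equivalent free ring carbons of 4 attacks in a Friedel–Crafts-type conjugate addition (three-component Yonemitsu-type condensation) to give 8; the neighbouring phenol then opens the dioxanedione by acyl substitution with loss of acetone and closes the six-membered aryl lactone.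

Step 4
Reactants: 9 8-hexanoyl-7-hydroxy-5-methoxy-2-oxochromane-3-carboxylic acid
Product: 11 8-hexanoyl-5-methoxy-2-oxo-7-(trimethylsilyloxy)chromane-3-carbonyl chloride, via bis(trimethylsilyl) derivative 10 (not isolated)
Conditions: N,O-bis(trimethylsilyl)acetamide, CH2Cl2, rt; then (COCl)2, cat. DMF, 0 °C → rt; volatiles removed, used crude
Reagents that add atoms: N,O-bis(trimethylsilyl)acetamide CC(=N[Si](C)(C)C)O[Si](C)(C)C; oxalyl chloride O=C(Cl)C(Cl)=O
Why: Silylation masks the chelated phenol and turns the acid into a silyl ester, which oxalyl chloride with catalytic DMF converts into the acid chloride under base-free Vilsmeier-type conditions, so that the malonyl C–H is not removed and the phenol is not acylated.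

Step 5
Reactants: 12 N-methoxy-N-methylpropanamide; 13 1-bromo-3-methylbut-2-ene (prenyl bromide)
Product: 14 N-methoxy-N,2,5-trimethylhex-4-enamide (racemic)
Conditions: LiN(iPr)2, THF, −78 °C; then 13, −78 → 0 °C
Reagents that add atoms: none
Why: SN2 alkylation of the lithium enolate of the N-methoxy-N-methylamide with the allylic bromide; the new tertiary centre is racemic and is erased later when it becomes trigonal.

Step 6
Reactants: 14 N-methoxy-N,2,5-trimethylhex-4-enamide; 15 pent-1-yne
Product: 16 7,10-dimethylundec-9-en-4-yn-6-one
Conditions: 15, n-BuLi, THF, −78 °C; then 14, −78 → 0 °C; dilute aq. HCl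
Reagents that add atoms: none
Why: Weinreb ketone synthesis: the lithium acetylide adds once to the N-methoxy-N-methylamide because the chelated tetrahedral adduct survives until the acidic quench.

Step 7
Reactants: 16 7,10-dimethylundec-9-en-4-yn-6-one; 17 (S)-2-(methoxymethyl)pyrrolidine
Product: 18 (4E)-4-[(2S)-2-(methoxymethyl)pyrrolidin-1-yl]-7,10-dimethylundeca-4,9-dien-6-one
Conditions: EtOH, rt
Reagents that add atoms: none
Why: Aza-Michael addition of the secondary amine to the ynone gives the E vinylogous amide and fixes nitrogen on the propyl-bearing carbon, so that the only hydrogen α to the carbonyl is the one on the future quaternary carbon.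

Step 8
Reactants: 18 (4E)-4-[(2S)-2-(methoxymethyl)pyrrolidin-1-yl]-7,10-dimethylundeca-4,9-dien-6-one; 11 8-hexanoyl-5-methoxy-2-oxo-7-(trimethylsilyloxy)chromane-3-carbonyl chloride
Product: 22 (4R)-2-[(3-hexanoyl-2,4-dihydroxy-6-methoxyphenyl)methyl]-3-hydroxy-6-{1-[(2S)-2-(methoxymethyl)pyrrolidin-1-yl]butylidene}-4-methyl-4-(3-methylbut-2-en-1-yl)cyclohex-2-ene-1,5-dione, via aminosiloxydiene 19 (not isolated), via acylketene 20 (not isolated), via seco-diketone 21 (not isolated)
Conditions: 18: KN(SiMe3)2, THF, −78 °C, then Me3SiCl; 11: Et3N, PhMe, −30 °C, cold filtration; mixed at −78 → −20 °C; Bu4N[Ph3SiF2] (10 mol%), −20 °C → rt; pH 7 buffer; preparative HPLC to separate the two quaternary-carbon epimers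
Reagents that add atoms: none
Why: Proposed new method: a (3+3) double C-acylation through two ketenes: the fully substituted terminal carbon of the 1-amino-3-siloxydiene 19 (the carbon activated by both N and OSi) adds to the ketene carbon of 20 to give 21 and with it the quaternary carbon, then catalytic fluoride (relayed by the liberated aryloxide) unmasks the β-keto aryl-lactone enolate, which expels the ring-A phenoxide by E1cB to a second acylketene that is trapped by the α-carbon of the re-formed vinylogous amide. The closest known reaction types are the terminal-carbon (Mukaiyama-type) acylation of 1,3-bis(silyloxy)- and aminosiloxy-dienes, the E1cB acylketene pathway of aryl β-keto esters and the C-acylation of enaminones (Stork-type), which have not been combined into such an annulation on this substrate class. Ring B closes by a 6-exo Dieckmann-type attack of the enamine carbon on the ketene (or lactone) carbonyl carbon, with the enamine C=C exocyclic to the new ring. The quaternary stereocentre arises from an E/Z-mixed dienol ether whose methyl and prenyl-CH2 groups are sterically alike, so no facial bias is counted on; the controlling element is the (S)-centre of the pyrrolidine auxiliary, which makes the two epimers diastereomers, and the epimer with the target configuration is secured by separation and cannot epimerise afterwards (no α-hydrogen). The step needs C- over O-acylation and the correct carbon pair: N and O of 18 are capped (N-alkyl, O-silyl) so that only its two α-carbons are nucleophilic, the two carbonyls of the malonyl unit end as equivalent ring positions so either may react first, and because the quaternary carbon is formed before ring closure neither a pyranone nor an aromatic phloroglucinol can form as a sink.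

Step 9
Reactants: 22 (4R)-2-[(3-hexanoyl-2,4-dihydroxy-6-methoxyphenyl)methyl]-3-hydroxy-6-{1-[(2S)-2-(methoxymethyl)pyrrolidin-1-yl]butylidene}-4-methyl-4-(3-methylbut-2-en-1-yl)cyclohex-2-ene-1,5-dione
Product: 23 Elaphopilosin B
Conditions: 1 M aq. HCl, THF, rt
Reagents that add atoms: water O
Why: Acid hydrolysis of the tertiary enaminone (protonation, water addition to the iminium carbon, loss of the amine) unveils the butanoyl group; the quaternary stereocentre has no α-hydrogen and cannot epimerise.

**Compound list**

1 | phloroglucinol | Oc1cc(O)cc(O)c1 | starting material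
2 | hexanoyl chloride | CCCCCC(=O)Cl | starting material
3 | 1-(2,4,6-trihydroxyphenyl)hexan-1-one | CCCCCC(=O)c1c(O)cc(O)cc1O | intermediate
4 | 1-(2,6-dihydroxy-4-methoxyphenyl)hexan-1-one | CCCCCC(=O)c1c(O)cc(OC)cc1O | intermediate
5 | 2,2-dimethyl-1,3-dioxane-4,6-dione (Meldrum's acid) | CC1(C)OC(=O)CC(=O)O1 | starting material
6 | formaldehyde | C=O | starting material
7 | 2,2-dimethyl-5-methylidene-1,3-dioxane-4,6-dione | C=C1C(=O)OC(C)(C)OC1=O | intermediate (not isolated)
8 | 5-[(3-hexanoyl-2,4-dihydroxy-6-methoxyphenyl)methyl]-2,2-dimethyl-1,3-dioxane-4,6-dione | CCCCCC(=O)c1c(O)cc(OC)c(CC2C(=O)OC(C)(C)OC2=O)c1O | intermediate (not isolated)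
9 | 8-hexanoyl-7-hydroxy-5-methoxy-2-oxochromane-3-carboxylic acid (racemic, labile centre) | CCCCCC(=O)c1c(O)cc(OC)c2CC(C(=O)O)C(=O)Oc12 | intermediate
10 | trimethylsilyl 8-hexanoyl-5-methoxy-2-oxo-7-(trimethylsilyloxy)chromane-3-carboxylate | CCCCCC(=O)c1c(O[Si](C)(C)C)cc(OC)c2CC(C(=O)O[Si](C)(C)C)C(=O)Oc12 | intermediate (not isolated)
11 | 8-hexanoyl-5-methoxy-2-oxo-7-(trimethylsilyloxy)chromane-3-carbonyl chloride | CCCCCC(=O)c1c(O[Si](C)(C)C)cc(OC)c2CC(C(=O)Cl)C(=O)Oc12 | intermediate
12 | N-methoxy-N-methylpropanamide | CCC(=O)N(C)OC | starting material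
13 | 1-bromo-3-methylbut-2-ene | CC(C)=CCBr | starting material
14 | N-methoxy-N,2,5-trimethylhex-4-enamide (racemic) | CC(C)=CCC(C)C(=O)N(C)OC | intermediate
15 | pent-1-yne | CCCC#C | starting material
16 | 7,10-dimethylundec-9-en-4-yn-6-one (racemic) | CCCC#CC(=O)C(C)CC=C(C)C | intermediate
17 | (S)-2-(methoxymethyl)pyrrolidine | COC[C@@H]1CCCN1 | starting material
18 | (4E)-4-[(2S)-2-(methoxymethyl)pyrrolidin-1-yl]-7,10-dimethylundeca-4,9-dien-6-one (both epimers at the methyl-bearing carbon) | CCC/C(N1CCC[C@H]1COC)=C\C(=O)C(C)CC=C(C)C | intermediate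
19 | 1-amino-3-siloxydiene: trimethylsilyl dienol ether of 18 (E/Z mixture at the fully substituted double bond) | CCC/C(N1CCC[C@H]1COC)=C\C(O[Si](C)(C)C)=C(C)CC=C(C)C | intermediate (not isolated)
20 | 8-hexanoyl-5-methoxy-3-(oxomethylidene)-7-(trimethylsilyloxy)chroman-2-one | CCCCCC(=O)c1c(O[Si](C)(C)C)cc(OC)c2CC(=C=O)C(=O)Oc12 | intermediate (not isolated)
21 | seco-diketone: the lactone of 20 acylated at the quaternary carbon of 18 (drawn as keto tautomer, present as its O-silyl enol ether or enolate; both epimers at the quaternary carbon) | CCCCCC(=O)c1c(O[Si](C)(C)C)cc(OC)c2CC(C(=O)C(C)(CC=C(C)C)C(=O)/C=C(\CCC)N3CCC[C@H]3COC)C(=O)Oc12 | intermediate (not isolated)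
22 | (4R)-2-[(3-hexanoyl-2,4-dihydroxy-6-methoxyphenyl)methyl]-3-hydroxy-6-{1-[(2S)-2-(methoxymethyl)pyrrolidin-1-yl]butylidene}-4-methyl-4-(3-methylbut-2-en-1-yl)cyclohex-2-ene-1,5-dione | CCCCCC(=O)c1c(O)cc(OC)c(CC2=C(O)[C@@](C)(CC=C(C)C)C(=O)C(=C(CCC)N3CCC[C@H]3COC)C2=O)c1O | intermediate
23 | Elaphopilosin B | CCCCCC(=O)c1c(O)cc(OC)c(CC2=C(O)[C@@](C)(CC=C(C)C)C(O)=C(C(=O)CCC)C2=O)c1O | target

**Step count and risks**

Total step count: 9. Longest linear sequence: 6 steps (1, 2, 3, 4, 8, 9).

Steps most likely to fail:

1. Step 8 (proposed new method). What may go wrong: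
   - deprotonation of 18 at the propyl CH2 instead of the α′-CH;
   - [2+2] collapse of the ketene/dienol-ether adduct to a cyclobutanone;
   - stalling at the silyl enol ether of 21;
   - co-elution of the two epimers, which differ only in a remote stereocentre.

   Fallback with known chemistry (ring B first, methylene bridge last): it sets out from 1, 13, 4 and 6 and returns at 23. Friedel–Crafts butanoylation of 1 (butanoyl chloride, AlCl3) should give 1-(2,4,6-trihydroxyphenyl)butan-1-one F1. C-Prenylation with 13 (aq. KOH, 0 °C) should give 1-[2,4,6-trihydroxy-3-(3-methylbut-2-en-1-yl)phenyl]butan-1-one F2. Dearomatising C-methylation at the prenylated carbon (MeI, NaOMe, MeOH) should give racemic 2-butanoyl-3,5-dihydroxy-4-methyl-4-(3-methylbut-2-en-1-yl)cyclohexa-2,5-dien-1-one F3. Resolution on a chiral stationary phase should give (4R)-2-butanoyl-3,5-dihydroxy-4-methyl-4-(3-methylbut-2-en-1-yl)cyclohexa-2,5-dien-1-one F4. Base-mediated condensation of F4 with 4 and 6 (the methylene-bridge formation used for dimeric acylphloroglucinols) should give 23.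

2. Step 3. What may go wrong: formaldehyde linking two molecules of 4 to a diarylmethane, a second alkylation at the remaining ring carbon, or loss of CO2 from 9 on warming.

   Fallback from 4 back to 9. Formylation (Cl2CHOMe, TiCl4, CH2Cl2) should give 3-hexanoyl-2,4-dihydroxy-6-methoxybenzaldehyde F5. Knoevenagel condensation with 5 (piperidinium acetate, EtOH) with spontaneous lactonisation should give 8-hexanoyl-7-hydroxy-5-methoxy-2-oxo-2H-chromene-3-carboxylic acid F6. Conjugate transfer hydrogenation of the ring C=C bond (diethyl 2,6-dimethyl-1,4-dihydropyridine-3,5-dicarboxylate, THF, 50 °C) should return 9.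

3. Step 4. What may go wrong: loss of CO2 from the malonic half-ester during silylation or concentration, or premature dehydrochlorination and dimerisation of the ketene.

   Fallback from 9 to 20 without an acid chloride. Coupling with pentafluorophenol (DCC, EtOAc, 0 °C) should give pentafluorophenyl 8-hexanoyl-7-hydroxy-5-methoxy-2-oxochromane-3-carboxylate F7. N,O-Bis(trimethylsilyl)acetamide should give pentafluorophenyl 8-hexanoyl-5-methoxy-2-oxo-7-(trimethylsilyloxy)chromane-3-carboxylate F8. Et3N at −30 °C should expel pentafluorophenoxide by E1cB and deliver ketene 20 for step 8.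

Further compounds
F1 | step 8 | 1-(2,4,6-trihydroxyphenyl)butan-1-one | CCCC(=O)c1c(O)cc(O)cc1O
F2 | step 8 | 1-[2,4,6-trihydroxy-3-(3-methylbut-2-en-1-yl)phenyl]butan-1-one | CCCC(=O)c1c(O)cc(O)c(CC=C(C)C)c1O
F3 | step 8 | racemic 2-butanoyl-3,5-dihydroxy-4-methyl-4-(3-methylbut-2-en-1-yl)cyclohexa-2,5-dien-1-one | O=C1C=C(O)C(C)(CC=C(C)C)C(O)=C1C(=O)CCC
F4 | step 8 | (4R)-2-butanoyl-3,5-dihydroxy-4-methyl-4-(3-methylbut-2-en-1-yl)cyclohexa-2,5-dien-1-one | O=C1C=C(O)[C@@](C)(CC=C(C)C)C(O)=C1C(=O)CCC
F5 | step 3 | 3-hexanoyl-2,4-dihydroxy-6-methoxybenzaldehyde | CCCCCC(=O)c1c(O)cc(OC)c(C=O)c1O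
F6 | step 3 | 8-hexanoyl-7-hydroxy-5-methoxy-2-oxo-2H-chromene-3-carboxylic acid | CCCCCC(=O)c1c(O)cc(OC)c2C=C(C(=O)O)C(=O)Oc12
F7 | step 4 | pentafluorophenyl 8-hexanoyl-7-hydroxy-5-methoxy-2-oxochromane-3-carboxylate | CCCCCC(=O)c1c(O)cc(OC)c2CC(C(=O)Oc3c(F)c(F)c(F)c(F)c3F)C(=O)Oc12
F8 | step 4 | pentafluorophenyl 8-hexanoyl-5-methoxy-2-oxo-7-(trimethylsilyloxy)chromane-3-carboxylate | CCCCCC(=O)c1c(O[Si](C)(C)C)cc(OC)c2CC(C(=O)Oc3c(F)c(F)c(F)c(F)c3F)C(=O)Oc12
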